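**Strategy.** Everything rests on cutting the C4a–C8a bond of ring A of the apigenin half. That ring (C4a, C5, C6, C7, C8, C8a; oxygen on C5, C7 and C8a, hydrogen on C6 and C8) is an unsubstituted acylphloroglucinol, the Claisen fold of a poly-β-carbonyl chain. In one operation Mg(OMe)2 opens a 4-hydroxy-2-pyrone to a chelated methyl 3,5,7,9-tetraoxo ester and closes the future C4a methylene onto the ester carbon (future C8a), creating the aromatic ring. The substrate is a 6-(4-aryl-2,4-dioxobutyl)-4-hydroxy-2-pyrone whose aryl group already carries the complete, benzyl-protected 6-aryloxy-4'-methoxyflavone half; it is reached by terminal aroylation of trilithiated tetraacetic acid lactone.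

Key step: step 8

Remark on the chemistry: no compound in the route has a stereocentre, so no configuration has to be set. Labels C2 to C8a are flavone positions of the apigenin half. Labels C1 to C9 count the open chain of 17 from its ester carbon (C1 = future C8a, C6 = future C4a, C9 = future C2). The 1,3-diketone of 16 is left unprotected on purpose, because its Mg2+ chelate serves as the protecting group during the fold.

**Route**

Step 1
Reactants: 1 2',4',6'-trihydroxyacetophenone
Product: 2 1-[2,4-bis(benzyloxy)-6-hydroxyphenyl]ethan-1-one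
Conditions: BnBr (2.1 equiv), K2CO3, DMF, 60 °C
Reagents that add atoms: benzyl bromide, BrCc1ccccc1
Why: Williamson etherification, in which the hydroxyl hydrogen-bonded to the acetyl group is the least nucleophilic, so two equivalents of benzyl bromide should alkylate the para hydroxyl and one of the two equivalent ortho hydroxyls and leave one chelated phenol.

Step 2
Reactants: 2 1-[2,4-bis(benzyloxy)-6-hydroxyphenyl]ethan-1-one
Product: 4 1-[2,4-bis(benzyloxy)-3,6-dihydroxyphenyl]ethan-1-one, via potassium aryl sulfate 3 (not isolated)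
Conditions: K2S2O8, 10% aq NaOH, pyridine, 15–20 °C; then aq HCl to pH 1, 90 °C
Reagents that add atoms: potassium peroxodisulfate (K2S2O8), [K+].[K+].[O-]S(=O)(=O)OOS(=O)(=O)[O-]
Why: Elbs persulfate oxidation, in which the phenoxide attacks the peroxide oxygen through the only free carbon para to its hydroxyl (ring C3, between the two benzyloxy groups) and acid hydrolysis of sulfate 3 should free the new phenol.

Step 3
Reactants: 4 1-[2,4-bis(benzyloxy)-3,6-dihydroxyphenyl]ethan-1-one; 5 methyl 4-fluorobenzoate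
Product: 6 methyl 4-[3-acetyl-2,6-bis(benzyloxy)-4-hydroxyphenoxy]benzoate
Conditions: Cs2CO3 (2.5 equiv), 5 (1.1 equiv), DMSO, 100 °C, Ar
Reagents that add atoms: none
Why: Nucleophilic aromatic substitution (SNAr), in which the electron-rich, non-chelated 3-phenoxide is far more nucleophilic than the acetyl-conjugated chelated 6-phenoxide and should displace fluoride para to the ester group that stabilises the Meisenheimer adduct.

Step 4
Reactants: 6 methyl 4-[3-acetyl-2,6-bis(benzyloxy)-4-hydroxyphenoxy]benzoate; 7 4-methoxybenzoyl chloride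
Product: 9 methyl 4-{2,6-bis(benzyloxy)-4-hydroxy-3-[3-(4-methoxyphenyl)-3-oxopropanoyl]phenoxy}benzoate, via dilithium enolate 8 (not isolated)
Conditions: LiN(SiMe3)2 (3.1 equiv), THF, −78 → −10 °C; then 7 (1.1 equiv), −78 → 0 °C; 1 M HCl
Reagents that add atoms: none
Why: Baker–Venkataraman-type aroylation, in which dilithium enolate 8 should be acylated by the acid chloride at low temperature much faster than it attacks the methyl ester, while the third equivalent of base stores the product as its diketonate and so prevents a second acylation.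

Step 5
Reactants: 9 methyl 4-{2,6-bis(benzyloxy)-4-hydroxy-3-[3-(4-methoxyphenyl)-3-oxopropanoyl]phenoxy}benzoate
Product: 10 methyl 4-{[5,7-bis(benzyloxy)-2-(4-methoxyphenyl)-4-oxo-4H-chromen-6-yl]oxy}benzoate
Conditions: p-TsOH·H2O (0.2 equiv), toluene, 90 °C
Reagents that add atoms: none
Why: Acid-catalysed cyclodehydration of an o-hydroxydibenzoylmethane, in which the phenol adds to the anisoyl carbonyl and loss of water should give the 4-pyranone, with benzyl ethers and methyl ester untouched by the sulfonic acid in toluene.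

Step 6
Reactants: 11 4-hydroxy-6-methyl-2H-pyran-2-one (triacetic acid lactone); 12 N-methoxy-N-methylacetamide
Product: 14 4-hydroxy-6-(2-oxopropyl)-2H-pyran-2-one (tetraacetic acid lactone), via dilithio pyrone 13 (not isolated)
Conditions: LiN(i-Pr)2 (2.2 equiv), THF, −78 → −20 °C; then 12 (1.1 equiv), −78 → 0 °C; 1 M HCl
Reagents that add atoms: none
Why: Weinreb ketone synthesis on a pyrone dianion, in which the methyl carbanion of 13 is the more reactive site and the N-methoxy-N-methyl amide should stop cleanly at the ketone stage until acidic work-up.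

Step 7
Reactants: 14 4-hydroxy-6-(2-oxopropyl)-2H-pyran-2-one; 10 methyl 4-{[5,7-bis(benzyloxy)-2-(4-methoxyphenyl)-4-oxo-4H-chromen-6-yl]oxy}benzoate
Product: 16 4-hydroxy-6-[4-(4-{[5,7-bis(benzyloxy)-2-(4-methoxyphenyl)-4-oxo-4H-chromen-6-yl]oxy}phenyl)-2,4-dioxobutyl]-2H-pyran-2-one, via trilithio pyrone 15 (not isolated)
Conditions: 14 (2.5 equiv), LiN(i-Pr)2 (7.5 equiv), THF, −78 → 0 °C; then 10 (1 equiv), −78 → 0 °C; cold 1 M HCl
Reagents that add atoms: none
Why: Polyanion Claisen acylation, in which the last-formed methyl-ketone carbanion of trianion 15 is its most nucleophilic site and should attack the non-enolisable aryl ester, the β-diketone formed being deprotonated at once, which stops further addition and is the reason for the excess of 15 with no free amide base left to touch the chromone.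

Step 8
Reactants: 16 4-hydroxy-6-[4-(4-{[5,7-bis(benzyloxy)-2-(4-methoxyphenyl)-4-oxo-4H-chromen-6-yl]oxy}phenyl)-2,4-dioxobutyl]-2H-pyran-2-one
Product: 18 1-(4-{[5,7-bis(benzyloxy)-2-(4-methoxyphenyl)-4-oxo-4H-chromen-6-yl]oxy}phenyl)-3-(2,4,6-trihydroxyphenyl)propane-1,3-dione, via open-chain tetraoxo ester 17 (not isolated)
Conditions: Mg(OMe)2 (10 equiv), MeOH/THF, 65 °C, Ar; then cold 1 M HCl
Reagents that add atoms: none
Why: Methoxide adds to the lactone carbonyl of the 4-hydroxy-2-pyrone and the ring opens to methyl 9-aryl-3,5,7,9-tetraoxononanoate 17, held on Mg2+ as a polyenolate; the carbanion at chain C6 (future C4a), flanked by the C5 and C7 carbonyls, attacks the ester carbon C1 (future C8a), methoxide leaves and enolisation gives the aromatic triol. The closest known reaction is the Mg(OMe)2-mediated Claisen cyclisation of pyrone-masked 3,5,7-triketo esters to acylphloroglucinols, the laboratory counterpart of the chalcone synthase fold. The single new ring closes in a 6-exo-trig mode onto the ester carbonyl, and no stereocentre is created. The step needs the Claisen closure C6 to C1 to beat the aldol closures C2 to C7, C4 to C9 and C8 to C3, which would lead to resorcylate, coumarin or aroylresorcinol isomers. Chelation by Mg2+ should tie the 1,3-dicarbonyl pairs into six-membered enolates, so that the ketones are masked while the ester remains the only free electrophile; the aryl ketone terminus cannot enolise toward the arene and is deactivated by its para-aryloxy donor, and aromatisation makes the Claisen closure irreversible. Benzyl ethers, the methyl ether, the diaryl ether and the existing chromone should be inert to Mg(OMe)2 in methanol.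

Step 9
Reactants: 18 1-(4-{[5,7-bis(benzyloxy)-2-(4-methoxyphenyl)-4-oxo-4H-chromen-6-yl]oxy}phenyl)-3-(2,4,6-trihydroxyphenyl)propane-1,3-dione
Product: 19 5,7-bis(benzyloxy)-6-[4-(5,7-dihydroxy-4-oxo-4H-chromen-2-yl)phenoxy]-2-(4-methoxyphenyl)-4H-chromen-4-one
Conditions: p-TsOH·H2O (0.2 equiv), AcOH, 70 °C
Reagents that add atoms: none
Why: Acid-catalysed cyclodehydration, in which either of the two equivalent ortho hydroxyls adds to the aroyl carbonyl (C2) and loss of water should close O1–C2 of the second chromone under conditions mild enough to keep the benzyl and methyl ethers.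

Step 10
Reactants: 19 5,7-bis(benzyloxy)-6-[4-(5,7-dihydroxy-4-oxo-4H-chromen-2-yl)phenoxy]-2-(4-methoxyphenyl)-4H-chromen-4-one
Product: 20 cryptomerin A, 6-[4-(5,7-dihydroxy-4-oxo-4H-chromen-2-yl)phenoxy]-5,7-dihydroxy-2-(4-methoxyphenyl)-4H-chromen-4-one
Conditions: H2 (1 atm), 10% Pd/C, THF/MeOH, 25 °C
Reagents that add atoms: none
Why: Hydrogenolysis of the two aryl benzyl ethers over palladium should be faster than hydrogenation of the chromone C2=C3 bonds and leaves the methyl ether and the diaryl ether alone, without generating benzyl cations that could alkylate the phloroglucinol ring.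

**Compound list**

1 | 2',4',6'-trihydroxyacetophenone | CC(=O)c1c(O)cc(O)cc1O | starting material
2 | 1-[2,4-bis(benzyloxy)-6-hydroxyphenyl]ethan-1-one | CC(=O)c1c(O)cc(OCc2ccccc2)cc1OCc1ccccc1 | intermediate
3 | potassium 3-acetyl-2,6-bis(benzyloxy)-4-hydroxyphenyl sulfate | CC(=O)c1c(O)cc(OCc2ccccc2)c(OS(=O)(=O)[O-])c1OCc1ccccc1.[K+] | intermediate
4 | 1-[2,4-bis(benzyloxy)-3,6-dihydroxyphenyl]ethan-1-one | CC(=O)c1c(O)cc(OCc2ccccc2)c(O)c1OCc1ccccc1 | intermediate
5 | methyl 4-fluorobenzoate | COC(=O)c1ccc(F)cc1 | starting material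
6 | methyl 4-[3-acetyl-2,6-bis(benzyloxy)-4-hydroxyphenoxy]benzoate | COC(=O)c1ccc(Oc2c(OCc3ccccc3)cc(O)c(C(C)=O)c2OCc2ccccc2)cc1 | intermediate
7 | 4-methoxybenzoyl chloride | COc1ccc(C(=O)Cl)cc1 | starting material
8 | dilithium enolate-phenoxide of 6 | C=C([O-])c1c([O-])cc(OCc2ccccc2)c(Oc2ccc(C(=O)OC)cc2)c1OCc1ccccc1.[Li+].[Li+] | intermediate
9 | methyl 4-{2,6-bis(benzyloxy)-4-hydroxy-3-[3-(4-methoxyphenyl)-3-oxopropanoyl]phenoxy}benzoate | COC(=O)c1ccc(Oc2c(OCc3ccccc3)cc(O)c(C(=O)CC(=O)c3ccc(OC)cc3)c2OCc2ccccc2)cc1 | intermediate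
10 | methyl 4-{[5,7-bis(benzyloxy)-2-(4-methoxyphenyl)-4-oxo-4H-chromen-6-yl]oxy}benzoate | COC(=O)c1ccc(Oc2c(OCc3ccccc3)cc3oc(-c4ccc(OC)cc4)cc(=O)c3c2OCc2ccccc2)cc1 | intermediate
11 | 4-hydroxy-6-methyl-2H-pyran-2-one (triacetic acid lactone) | Cc1cc(O)cc(=O)o1 | starting material
12 | N-methoxy-N-methylacetamide | CC(=O)N(C)OC | starting material
13 | dilithio derivative of 11 (O4, C6-methyl dianion) | [CH2-]c1cc([O-])cc(=O)o1.[Li+].[Li+] | intermediate
14 | 4-hydroxy-6-(2-oxopropyl)-2H-pyran-2-one (tetraacetic acid lactone) | CC(=O)Cc1cc(O)cc(=O)o1 | intermediate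
15 | trilithio derivative of 14 (O4, pyrone-CH, terminal CH2 trianion) | [CH2-]C(=O)[CH-]c1cc([O-])cc(=O)o1.[Li+].[Li+].[Li+] | intermediate
16 | 4-hydroxy-6-[4-(4-{[5,7-bis(benzyloxy)-2-(4-methoxyphenyl)-4-oxo-4H-chromen-6-yl]oxy}phenyl)-2,4-dioxobutyl]-2H-pyran-2-one | O=c1cc(O)cc(CC(=O)CC(=O)c2ccc(Oc3c(OCc4ccccc4)cc4oc(-c5ccc(OC)cc5)cc(=O)c4c3OCc3ccccc3)cc2)o1 | intermediate
17 | methyl 9-(4-{[5,7-bis(benzyloxy)-2-(4-methoxyphenyl)-4-oxo-4H-chromen-6-yl]oxy}phenyl)-3,5,7,9-tetraoxononanoate (present as its Mg2+ polyenolate) | COC(=O)CC(=O)CC(=O)CC(=O)CC(=O)c1ccc(Oc2c(OCc3ccccc3)cc3oc(-c4ccc(OC)cc4)cc(=O)c3c2OCc2ccccc2)cc1 | intermediate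
18 | 1-(4-{[5,7-bis(benzyloxy)-2-(4-methoxyphenyl)-4-oxo-4H-chromen-6-yl]oxy}phenyl)-3-(2,4,6-trihydroxyphenyl)propane-1,3-dione | O=C(CC(=O)c1c(O)cc(O)cc1O)c1ccc(Oc2c(OCc3ccccc3)cc3oc(-c4ccc(OC)cc4)cc(=O)c3c2OCc2ccccc2)cc1 | intermediate
19 | 5,7-bis(benzyloxy)-6-[4-(5,7-dihydroxy-4-oxo-4H-chromen-2-yl)phenoxy]-2-(4-methoxyphenyl)-4H-chromen-4-one | COc1ccc(-c2cc(=O)c3c(OCc4ccccc4)c(Oc4ccc(-c5cc(=O)c6c(O)cc(O)cc6o5)cc4)c(OCc4ccccc4)cc3o2)cc1 | intermediate
20 | cryptomerin A, 6-[4-(5,7-dihydroxy-4-oxo-4H-chromen-2-yl)phenoxy]-5,7-dihydroxy-2-(4-methoxyphenyl)-4H-chromen-4-one | COc1ccc(-c2cc(=O)c3c(O)c(Oc4ccc(-c5cc(=O)c6c(O)cc(O)cc6o5)cc4)c(O)cc3o2)cc1 | target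

**Step count**

Total step count: 10. Longest linear sequence: 9 (steps 1, 2, 3, 4, 5, 7, 8, 9, 10); step 6 is the side branch.

**Steps most likely to fail**

1. Step 8. The opened polyketone may fold through an aldol pathway onto the C7 or C9 ketone faster than through the Claisen pathway onto the ester, or the pyrone may simply re-close, so that the phloroglucinol ring does not form selectively. This chain is one carbonyl longer than the triketo esters for which the fold is established. The fallback buys ring A instead of folding it. It sets out from ester 10 and uses acetophenone 2 again. Crossed Claisen condensation of the dilithium enolate of 2 (LiN(SiMe3)2, THF, −78 → 25 °C) with 10 would give 1-[2,4-bis(benzyloxy)-6-hydroxyphenyl]-3-(4-{[5,7-bis(benzyloxy)-2-(4-methoxyphenyl)-4-oxo-4H-chromen-6-yl]oxy}phenyl)propane-1,3-dione F1. Cyclodehydration with p-TsOH·H2O in AcOH at 70 °C would give 5,7-bis(benzyloxy)-6-{4-[5,7-bis(benzyloxy)-4-oxo-4H-chromen-2-yl]phenoxy}-2-(4-methoxyphenyl)-4H-chromen-4-one F2. Hydrogenolysis under the conditions of step 10 would remove all four benzyl groups and come back to the route at 20.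

2. Step 7. The third deprotonation of 14 may stay incomplete, proton transfer from the acidic diketone product may quench the terminal carbanion before it reaches the ester, or the carbanion may add to the chromone of 10. The fallback replaces the trianion by the well-behaved dianion and builds the chain from the aryl side. It sets out from 10. The lithium enolate of 12 (LiN(i-Pr)2, THF, −78 °C) would be condensed with 10 to 3-(4-{[5,7-bis(benzyloxy)-2-(4-methoxyphenyl)-4-oxo-4H-chromen-6-yl]oxy}phenyl)-N-methoxy-N-methyl-3-oxopropanamide F3. The aryl ketone would be protected with 1,2-bis(trimethylsilyloxy)ethane and catalytic Me3SiOTf in CH2Cl2 at −20 °C as 2-[2-(4-{[5,7-bis(benzyloxy)-2-(4-methoxyphenyl)-4-oxo-4H-chromen-6-yl]oxy}phenyl)-1,3-dioxolan-2-yl]-N-methoxy-N-methylacetamide F4. Dilithio pyrone 13, made from 11 as in step 6, would be acylated by this Weinreb amide to 6-{3-[2-(4-{[5,7-bis(benzyloxy)-2-(4-methoxyphenyl)-4-oxo-4H-chromen-6-yl]oxy}phenyl)-1,3-dioxolan-2-yl]-2-oxopropyl}-4-hydroxy-2H-pyran-2-one F5. 1 M HCl in THF at 25 °C would release the aryl ketone and come back to the route at 16.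

3. Step 2. Attack of peroxodisulfate on the poorly soluble, chelated phenoxide may be slow, and over-oxidation of the electron-rich hydroquinone may compete, so conversion can stall. The fallback reaches the same oxidation pattern through the quinone. It sets out from 2. Teuber oxidation with (KSO3)2NO in KH2PO4-buffered acetone/water at 25 °C would oxidise the free para position to 2-acetyl-3,5-bis(benzyloxy)cyclohexa-2,5-diene-1,4-dione F6. Reduction with Na2S2O4 in EtOAc/water would give the hydroquinone and come back to the route at 4.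

**Further compounds**

F1 | step 8 | 1-[2,4-bis(benzyloxy)-6-hydroxyphenyl]-3-(4-{[5,7-bis(benzyloxy)-2-(4-methoxyphenyl)-4-oxo-4H-chromen-6-yl]oxy}phenyl)propane-1,3-dione | O=C(CC(=O)c1c(O)cc(OCc2ccccc2)cc1OCc1ccccc1)c1ccc(Oc2c(OCc3ccccc3)cc3oc(-c4ccc(OC)cc4)cc(=O)c3c2OCc2ccccc2)cc1
F2 | step 8 | 5,7-bis(benzyloxy)-6-{4-[5,7-bis(benzyloxy)-4-oxo-4H-chromen-2-yl]phenoxy}-2-(4-methoxyphenyl)-4H-chromen-4-one | COc1ccc(-c2cc(=O)c3c(OCc4ccccc4)c(Oc4ccc(-c5cc(=O)c6c(OCc7ccccc7)cc(OCc7ccccc7)cc6o5)cc4)c(OCc4ccccc4)cc3o2)cc1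
F3 | step 7 | 3-(4-{[5,7-bis(benzyloxy)-2-(4-methoxyphenyl)-4-oxo-4H-chromen-6-yl]oxy}phenyl)-N-methoxy-N-methyl-3-oxopropanamide | CON(C)C(=O)CC(=O)c1ccc(Oc2c(OCc3ccccc3)cc3oc(-c4ccc(OC)cc4)cc(=O)c3c2OCc2ccccc2)cc1
F4 | step 7 | 2-[2-(4-{[5,7-bis(benzyloxy)-2-(4-methoxyphenyl)-4-oxo-4H-chromen-6-yl]oxy}phenyl)-1,3-dioxolan-2-yl]-N-methoxy-N-methylacetamide | CON(C)C(=O)CC1(OCCO1)c1ccc(Oc2c(OCc3ccccc3)cc3oc(-c4ccc(OC)cc4)cc(=O)c3c2OCc2ccccc2)cc1
F5 | step 7 | 6-{3-[2-(4-{[5,7-bis(benzyloxy)-2-(4-methoxyphenyl)-4-oxo-4H-chromen-6-yl]oxy}phenyl)-1,3-dioxolan-2-yl]-2-oxopropyl}-4-hydroxy-2H-pyran-2-one | O=c1cc(O)cc(CC(=O)CC2(OCCO2)c2ccc(Oc3c(OCc4ccccc4)cc4oc(-c5ccc(OC)cc5)cc(=O)c4c3OCc3ccccc3)cc2)o1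
F6 | step 2 | 2-acetyl-3,5-bis(benzyloxy)cyclohexa-2,5-diene-1,4-dione | CC(=O)C1=C(OCc2ccccc2)C(=O)C(OCc2ccccc2)=CC1=O
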